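**Plan**
- The target is (2S)-2-(3,4-dimethoxyphenyl)-5,7,8-trimethoxychroman-4-one. The C4 ketone is traced back to a silyl-protected cis-flavan-4-ol, and the C5 and C8 methyl ethers to a hydroquinone.
- Ring A is a pentasubstituted benzene with para oxygens on C5 and C8, a methoxy on C7 and hydrogen on C6, fused to the enol-ether carbons C4a and C8a of ring C. A 4-(dihydropyran-6-yl)-4-hydroxy-3-methoxycyclobutenone turns into exactly this pattern on heating, so ring A is cut at C4a–C5 and folded back to the four-membered ring.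
- The cyclobutenone is cut from ring C at C8–C8a, giving a C6-lithiated dihydropyran and methyl semisquarate. Ring C is cut at O1–C2 and C3–C4, giving veratraldehyde and Danishefsky's diene.
- Forward order: ring C by catalytic asymmetric hetero-Diels–Alder reaction, then attachment of the four-membered ring, then ring A by thermal benzannulation, then methylation, desilylation and oxidation.
- Stereochemistry: C2 (S) comes from catalyst control in the cycloaddition. C4 is a temporary centre set cis to the aryl group by Luche reduction and erased in the last step; it keeps C2 from racemising by ring opening until then.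

Key step: step 6

Assumption: the (S)-BINOL/Ti(OiPr)4 catalyst is taken to direct the diene to the Si face of the aryl aldehyde, as this ligand does in related carbonyl additions; if the opposite sense were found, the (R)-ligand would be used and nothing else changes.

**Route**

Step 1
Reactants: 1 3,4-dimethoxybenzaldehyde; 2 (E)-1-methoxy-3-(trimethylsilyloxy)buta-1,3-diene
Product: 4 (2S)-2-(3,4-dimethoxyphenyl)-2,3-dihydro-4H-pyran-4-one, via aldol silyl ether 3 (not isolated)
Conditions: (S)-BINOL (20 mol%), Ti(OiPr)4 (20 mol%), 4 Å molecular sieves, Et2O, −20 °C; then CF3CO2H, CH2Cl2, 0 °C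
Reagents that add atoms: none
Why: BINOL–titanium Lewis-acid catalysis of the Mukaiyama aldol addition of the siloxydiene to the aldehyde (formal hetero-Diels–Alder reaction) on the Si face should set C2 as S, and acid then closes aldol 3 to the dihydropyranone with loss of methanol.

Step 2
Reactants: 4 (2S)-2-(3,4-dimethoxyphenyl)-2,3-dihydro-4H-pyran-4-one
Product: 5 (2S,4S)-2-(3,4-dimethoxyphenyl)-3,4-dihydro-2H-pyran-4-ol
Conditions: NaBH4, CeCl3·7H2O, MeOH, −78 °C
Reagents that add atoms: none
Why: Luche 1,2-reduction of the vinylogous ester, in which axial hydride delivery to the half-chair carrying the equatorial aryl group should give the equatorial C4 alcohol cis to the aryl group (4S).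

Step 3
Reactants: 5 (2S,4S)-2-(3,4-dimethoxyphenyl)-3,4-dihydro-2H-pyran-4-ol
Product: 6 (2S,4S)-2-(3,4-dimethoxyphenyl)-4-(triisopropylsilyloxy)-3,4-dihydro-2H-pyran
Conditions: TIPSCl, imidazole, DMF, 40 °C
Reagents that add atoms: triisopropylsilyl chloride, CC(C)[Si](Cl)(C(C)C)C(C)C
Why: Base-mediated silylation of the secondary allylic alcohol; the triisopropylsilyl ether is chosen because it has no Si–CH3 hydrogens to compete in the later lithiation and is cleaved by fluoride.

Step 4
Reactants: 7 dimethyl squarate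
Product: 9 3-methoxycyclobut-3-ene-1,2-dione (methyl semisquarate), via hydroxycyclobutenone 8 (not isolated)
Conditions: LiAlH(OtBu)3, THF, −78 → 0 °C; aqueous work-up; then HCl (12 M, cat.), CH2Cl2, rt
Reagents that add atoms: none
Why: Hydride 1,2-addition to one squarate carbonyl followed by acid-catalysed loss of methanol with 1,3-carbonyl transposition, the standard conversion of dialkyl squarates into 3-alkoxycyclobutenediones.

Step 5
Reactants: 6 (2S,4S)-2-(3,4-dimethoxyphenyl)-4-(triisopropylsilyloxy)-3,4-dihydro-2H-pyran; 9 3-methoxycyclobut-3-ene-1,2-dione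
Product: 11 4-[(2S,4S)-2-(3,4-dimethoxyphenyl)-4-(triisopropylsilyloxy)-3,4-dihydro-2H-pyran-6-yl]-4-hydroxy-3-methoxycyclobut-2-en-1-one (both carbinol epimers), via vinyllithium 10 (not isolated)
Conditions: t-BuLi (1.5 equiv), THF, −78 → 0 °C; recool to −78 °C and transfer into 9 (1.5 equiv), THF, −78 °C; NH4Cl (aq), −78 °C
Reagents that add atoms: none
Why: α-Deprotonation of the cyclic enol ether at C6 (α-alkoxyvinyllithium formation) followed by 1,2-addition to the ketone carbonyl next to the methoxy-bearing carbon of 9, which is more electrophilic than the vinylogous ester carbonyl; the new carbinol centre is left uncontrolled because step 6 destroys it.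

Step 6
Reactants: 11 4-[(2S,4S)-2-(3,4-dimethoxyphenyl)-4-(triisopropylsilyloxy)-3,4-dihydro-2H-pyran-6-yl]-4-hydroxy-3-methoxycyclobut-2-en-1-one
Product: 14 (2S,4S)-2-(3,4-dimethoxyphenyl)-7-methoxy-4-(triisopropylsilyloxy)chromane-5,8-diol, via dienylketene 12 (not isolated), via cyclohexadienone 13 (not isolated)
Conditions: degassed toluene, 110 °C, argon; concentrate under argon and use at once
Reagents that add atoms: none
Why: Heating should open the cyclobutenone C1–C4 bond by a conrotatory 4π process in which the donor hydroxyl turns outward and the dihydropyranyl group inward, giving (Z)-dienylketene 12; a thermal disrotatory 6π electrocyclisation then joins the ketene carbon to pyran C5 (the C4a–C5 bond of the target) to give cyclohexadienone 13, which enolises to the aromatic hydroquinone 14. This is the Moore rearrangement of 4-alkenyl-4-hydroxycyclobutenones, a reaction known for adducts of 2-lithiated dihydropyrans with squarate-derived diones. Ring A closes by the 6π electrocyclic mode as a six-membered carbocycle, and the enol-ether double bond of ring C becomes the C4a–C8a bond. No lasting stereocentre is formed: the carbinol centre of 11 and the transient C4a centre of 13 are both erased, while C2 and C4 are not touched. The step needs outward rotation of the hydroxyl, which its donor character secures, and the ring A pattern is already fixed by the constitution of 11 (carbinol carbon becomes C8, methoxy carbon C7, the CH carbon C6, the ketene carbon C5).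

Step 7
Reactants: 14 (2S,4S)-2-(3,4-dimethoxyphenyl)-7-methoxy-4-(triisopropylsilyloxy)chromane-5,8-diol
Product: 15 (2S,4S)-2-(3,4-dimethoxyphenyl)-5,7,8-trimethoxy-4-(triisopropylsilyloxy)chromane
Conditions: Me2SO4, K2CO3, degassed acetone, reflux, argon
Reagents that add atoms: dimethyl sulfate, COS(=O)(=O)OC
Why: Williamson O-methylation of both phenols; with no C4 carbonyl present the C5 hydroxyl is not held in a hydrogen bond and should alkylate as readily as the C8 hydroxyl.

Step 8
Reactants: 15 (2S,4S)-2-(3,4-dimethoxyphenyl)-5,7,8-trimethoxy-4-(triisopropylsilyloxy)chromane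
Product: 16 (2S,4S)-2-(3,4-dimethoxyphenyl)-5,7,8-trimethoxychroman-4-ol
Conditions: Bu4NF, THF, 0 °C → rt
Reagents that add atoms: none
Why: Fluoride-induced cleavage of the silyl ether, driven by Si–F bond formation, under basic conditions that leave the aryl methyl ethers, the acid-sensitive benzylic alcohol and both stereocentres intact.

Step 9
Reactants: 16 (2S,4S)-2-(3,4-dimethoxyphenyl)-5,7,8-trimethoxychroman-4-ol
Product: 17 (2S)-2-(3,4-dimethoxyphenyl)-5,7,8-trimethoxychroman-4-one
Conditions: Dess–Martin periodinane, NaHCO3, CH2Cl2, 0 °C → rt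
Reagents that add atoms: none
Why: Dess–Martin oxidation of the benzylic secondary alcohol under buffered, non-basic conditions that should not open the flavanone to the chalcone, so C2 keeps its S configuration.

**Compound list**

1 | 3,4-dimethoxybenzaldehyde (veratraldehyde) | COc1ccc(C=O)cc1OC | starting material
2 | (E)-1-methoxy-3-(trimethylsilyloxy)buta-1,3-diene | CO/C=C/C(=C)O[Si](C)(C)C | starting material
3 | (1E,5S)-5-(3,4-dimethoxyphenyl)-1-methoxy-5-(trimethylsilyloxy)pent-1-en-3-one (not isolated) | COc1ccc([C@H](CC(=O)/C=C/OC)O[Si](C)(C)C)cc1OC | intermediate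
4 | (2S)-2-(3,4-dimethoxyphenyl)-2,3-dihydro-4H-pyran-4-one | COc1ccc([C@@H]2CC(=O)C=CO2)cc1OC | intermediate
5 | (2S,4S)-2-(3,4-dimethoxyphenyl)-3,4-dihydro-2H-pyran-4-ol | COc1ccc([C@@H]2C[C@H](O)C=CO2)cc1OC | intermediate
6 | (2S,4S)-2-(3,4-dimethoxyphenyl)-4-(triisopropylsilyloxy)-3,4-dihydro-2H-pyran | COc1ccc([C@@H]2C[C@H](O[Si](C(C)C)(C(C)C)C(C)C)C=CO2)cc1OC | intermediate
7 | dimethyl squarate (3,4-dimethoxycyclobut-3-ene-1,2-dione) | COC1=C(OC)C(=O)C1=O | starting material
8 | 4-hydroxy-2,3-dimethoxycyclobut-2-en-1-one (racemic, not isolated) | COC1=C(OC)C(O)C1=O | intermediate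
9 | 3-methoxycyclobut-3-ene-1,2-dione (methyl semisquarate) | COC1=CC(=O)C1=O | intermediate
10 | [(2S,4S)-2-(3,4-dimethoxyphenyl)-4-(triisopropylsilyloxy)-3,4-dihydro-2H-pyran-6-yl]lithium (not isolated) | COc1ccc([C@@H]2C[C@H](O[Si](C(C)C)(C(C)C)C(C)C)C=C([Li])O2)cc1OC | intermediate
11 | 4-[(2S,4S)-2-(3,4-dimethoxyphenyl)-4-(triisopropylsilyloxy)-3,4-dihydro-2H-pyran-6-yl]-4-hydroxy-3-methoxycyclobut-2-en-1-one (carbinol epimers) | COc1ccc([C@@H]2C[C@H](O[Si](C(C)C)(C(C)C)C(C)C)C=C(C3(O)C(OC)=CC3=O)O2)cc1OC | intermediate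
12 | (3Z)-4-[(2S,4S)-2-(3,4-dimethoxyphenyl)-4-(triisopropylsilyloxy)-3,4-dihydro-2H-pyran-6-yl]-4-hydroxy-3-methoxybuta-1,3-dien-1-one (not isolated) | COc1ccc([C@@H]2C[C@H](O[Si](C(C)C)(C(C)C)C(C)C)C=C(/C(O)=C(OC)\C=C=O)O2)cc1OC | intermediate
13 | (2S,4S)-2-(3,4-dimethoxyphenyl)-8-hydroxy-7-methoxy-4-(triisopropylsilyloxy)-2,3,4,4a-tetrahydro-5H-chromen-5-one (C4a epimers, not isolated) | COc1ccc([C@@H]2C[C@H](O[Si](C(C)C)(C(C)C)C(C)C)C3C(=O)C=C(OC)C(O)=C3O2)cc1OC | intermediate
14 | (2S,4S)-2-(3,4-dimethoxyphenyl)-7-methoxy-4-(triisopropylsilyloxy)chromane-5,8-diol | COc1ccc([C@@H]2C[C@H](O[Si](C(C)C)(C(C)C)C(C)C)c3c(O)cc(OC)c(O)c3O2)cc1OC | intermediate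
15 | (2S,4S)-2-(3,4-dimethoxyphenyl)-5,7,8-trimethoxy-4-(triisopropylsilyloxy)chromane | COc1ccc([C@@H]2C[C@H](O[Si](C(C)C)(C(C)C)C(C)C)c3c(OC)cc(OC)c(OC)c3O2)cc1OC | intermediate
16 | (2S,4S)-2-(3,4-dimethoxyphenyl)-5,7,8-trimethoxychroman-4-ol | COc1ccc([C@@H]2C[C@H](O)c3c(OC)cc(OC)c(OC)c3O2)cc1OC | intermediate
17 | (2S)-2-(3,4-dimethoxyphenyl)-5,7,8-trimethoxychroman-4-one | COc1ccc([C@@H]2CC(=O)c3c(OC)cc(OC)c(OC)c3O2)cc1OC | target

**Step count and risks**

Total steps: 9. Longest linear sequence: 8 (steps 1–3 and 5–9 from veratraldehyde); step 4 is a one-step side branch.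

Step 5. The deprotonation may lose site selectivity: t-BuLi can remove the benzylic C2 hydrogen or an aryl hydrogen ortho to a methoxy group instead of the C6 vinyl hydrogen, and any surviving base would attack the semisquarate. The fallback makes the C6 anion by tin–lithium exchange instead of deprotonation. It sets out from 6: oxidation of the enol ether with pyridinium chlorochromate (C5H5NH[CrO3Cl]) in CH2Cl2 should give the lactone (4S,6S)-6-(3,4-dimethoxyphenyl)-4-(triisopropylsilyloxy)tetrahydro-2H-pyran-2-one F1. Enolisation with KN(SiMe3)2 and trapping with (PhO)2P(O)Cl in THF/HMPA at −78 °C should give the ketene acetal phosphate diphenyl (2S,4S)-2-(3,4-dimethoxyphenyl)-4-(triisopropylsilyloxy)-3,4-dihydro-2H-pyran-6-yl phosphate F2. Coupling with Me3SnSnMe3 under Pd(PPh3)4 and LiCl in THF at reflux should give the stannane trimethyl[(2S,4S)-2-(3,4-dimethoxyphenyl)-4-(triisopropylsilyloxy)-3,4-dihydro-2H-pyran-6-yl]stannane F3. MeLi in THF at −78 °C then exchanges tin for lithium, and the route is rejoined at vinyllithium 10, which is added to 9 as in step 5.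

Step 6. The very electron-rich hydroquinone may oxidise in air and degrade during concentration and transfer, so that material is lost between the benzannulation and the methylation. The fallback moves through the quinone oxidation level. It sets out from 11: after the thermolysis in toluene, Ag2O is added to the cooled solution, which should give the stable, chromatographable quinone (2S,4S)-2-(3,4-dimethoxyphenyl)-7-methoxy-4-(triisopropylsilyloxy)-3,4-dihydro-2H-chromene-5,8-dione F4. Reductive methylation (Na2S2O4, then Me2SO4, KOH, Bu4NBr, THF/H2O, under argon) reduces the quinone in the flask and methylates both phenols, and the route is rejoined at 15.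

Step 1. The electron-rich aldehyde may turn over slowly and give poor facial discrimination at the catalyst, so that C2 is formed with insufficient enantiopurity. The fallback replaces asymmetric catalysis by a racemic cycloaddition and classical resolution. It sets out from 1 and 2: ZnCl2 in THF at rt followed by CF3CO2H should give the racemic pyranone (±)-2-(3,4-dimethoxyphenyl)-2,3-dihydro-4H-pyran-4-one F5, and Luche reduction the racemic cis alcohol (±)-cis-2-(3,4-dimethoxyphenyl)-3,4-dihydro-2H-pyran-4-ol F6. Esterification with (S)-2-methoxy-2-phenylacetic acid (DCC, DMAP, CH2Cl2) should give two diastereomeric esters, (2S,4S)-2-(3,4-dimethoxyphenyl)-3,4-dihydro-2H-pyran-4-yl (S)-2-methoxy-2-phenylacetate F7 and (2R,4R)-2-(3,4-dimethoxyphenyl)-3,4-dihydro-2H-pyran-4-yl (S)-2-methoxy-2-phenylacetate F8, to be separated by chromatography on base-washed silica. Methanolysis of F7 (K2CO3, MeOH) rejoins the route at 5.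

**Further compounds**

F1 | step 5 | (4S,6S)-6-(3,4-dimethoxyphenyl)-4-(triisopropylsilyloxy)tetrahydro-2H-pyran-2-one | COc1ccc([C@@H]2C[C@H](O[Si](C(C)C)(C(C)C)C(C)C)CC(=O)O2)cc1OC
F2 | step 5 | diphenyl (2S,4S)-2-(3,4-dimethoxyphenyl)-4-(triisopropylsilyloxy)-3,4-dihydro-2H-pyran-6-yl phosphate | COc1ccc([C@@H]2C[C@H](O[Si](C(C)C)(C(C)C)C(C)C)C=C(OP(=O)(Oc3ccccc3)Oc3ccccc3)O2)cc1OC
F3 | step 5 | trimethyl[(2S,4S)-2-(3,4-dimethoxyphenyl)-4-(triisopropylsilyloxy)-3,4-dihydro-2H-pyran-6-yl]stannane | COc1ccc([C@@H]2C[C@H](O[Si](C(C)C)(C(C)C)C(C)C)C=C([Sn](C)(C)C)O2)cc1OC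
F4 | step 6 | (2S,4S)-2-(3,4-dimethoxyphenyl)-7-methoxy-4-(triisopropylsilyloxy)-3,4-dihydro-2H-chromene-5,8-dione | COc1ccc([C@@H]2C[C@H](O[Si](C(C)C)(C(C)C)C(C)C)C3=C(O2)C(=O)C(OC)=CC3=O)cc1OC
F5 | step 1 | (±)-2-(3,4-dimethoxyphenyl)-2,3-dihydro-4H-pyran-4-one (racemate) | COc1ccc(C2CC(=O)C=CO2)cc1OC
F6 | step 1 | (±)-cis-2-(3,4-dimethoxyphenyl)-3,4-dihydro-2H-pyran-4-ol (racemate, relative configuration cis) | COc1ccc(C2CC(O)C=CO2)cc1OC
F7 | step 1 | (2S,4S)-2-(3,4-dimethoxyphenyl)-3,4-dihydro-2H-pyran-4-yl (S)-2-methoxy-2-phenylacetate | COc1ccc([C@@H]2C[C@H](OC(=O)[C@@H](OC)c3ccccc3)C=CO2)cc1OC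
F8 | step 1 | (2R,4R)-2-(3,4-dimethoxyphenyl)-3,4-dihydro-2H-pyran-4-yl (S)-2-methoxy-2-phenylacetate | COc1ccc([C@H]2C[C@@H](OC(=O)[C@@H](OC)c3ccccc3)C=CO2)cc1OC
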